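**Retrosynthetic overview**
- The usual aniline/β-keto ester or Camps condensation is set aside; the chain is cut between its C-1 and C-2, giving the lateral dianion of 3-methoxy-2-methylquinolin-4(1H)-one and an ω-bromo tertiary carbinol.
- The quinolone core is cut at N1–C2 (6-endo aza-Michael onto an α-methoxy allenyl ketone) and at C3–C4 (acylation of C-1-lithiated methoxyallene by an anthranilic Weinreb amide).
- Ring order: the benzene ring is bought; the pyridone ring is the only ring formed (step 2), with the C-3 methoxy group arriving inside the allene.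
- The bromo carbinol comes from methyl 10-bromodecanoate and MeMgBr.

Assumption: the target SMILES has no stereocentre and no stereogenic double bond, so the compound is achiral and no stereocontrol is needed; compounds 1, 4 and 5 are taken as catalogue chemicals.

**Step 1**
Reactants: 1 methyl 10-bromodecanoate
Product: 3 11-bromo-2-methylundecan-2-ol, via 11-bromoundecan-2-one 2 (not isolated)
Conditions: MeMgBr (2.5 equiv), THF, 0 °C → rt; then 1 M HCl, 0 °C
Reagents that add atoms: methylmagnesium bromide, C[Mg]Br (both new methyl groups)
Why: Double Grignard addition to the ester (acyl substitution to ketone 2, then 1,2-addition) gives the tertiary alcohol, and the primary C–Br bond does not couple with MeMgBr at or below room temperature without a copper catalyst; no stereocentre is formed.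

**Step 2**
Reactants: 4 methoxyallene (1-methoxypropa-1,2-diene); 5 2-amino-N-methoxy-N-methylbenzamide
Product: 8 3-methoxy-2-methylquinolin-4(1H)-one, via 1-lithio-1-methoxyallene 6 (not isolated), via 1-(2-aminophenyl)-2-methoxybuta-2,3-dien-1-one 7 (not isolated)
Conditions: 4 (3.3 equiv), n-BuLi (3.0 equiv), THF, −40 °C; 5 (1.0 equiv), −78 → −20 °C; sat. aq NH4Cl; crude 7, K2CO3 (0.2 equiv), MeCN, 60 °C
Reagents that add atoms: n-butyllithium, [Li]CCCC (supplies only the lithium of intermediate 6; nothing from it remains in 8)
Why: Proposed new method: C-1-lithiated methoxyallene acylates the Weinreb amide (Weinreb ketone synthesis; excess reagent absorbs the NH2 protons and the chelated adduct prevents over-addition), and in the released α-methoxy allenyl ketone 7 the aniline nitrogen attacks the electrophilic central allene carbon in a 6-endo aza-Michael addition, after which a proton shift gives the 4-quinolone with OMe at C-3 and the former allene terminus as the 2-methyl group; the closest known reactions are the acylation of lithiated alkoxyallenes by Weinreb or morpholine amides, the 6-endo cyclisation of 2-aminophenyl ynones to 4-quinolones and amine conjugate addition to allenyl ketones; no stereocentre is formed.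

**Step 3**
Reactants: 8 3-methoxy-2-methylquinolin-4(1H)-one; 3 11-bromo-2-methylundecan-2-ol
Product: 11 2-(11-hydroxy-11-methyldodecyl)-3-methoxyquinolin-4(1H)-one, via lithium 2-(lithiomethyl)-3-methoxyquinolin-4-olate 9 (not isolated), via lithium 11-bromo-2-methylundecan-2-olate 10 (not isolated)
Conditions: 8 (1.2 equiv), LiN(i-Pr)2 (2.5 equiv), THF/DMPU, −78 → 0 °C; separately 3 (1.0 equiv), LiN(i-Pr)2 (1.0 equiv), THF, −78 °C; combine, −78 °C → rt; sat. aq NH4Cl
Reagents that add atoms: lithium diisopropylamide, [Li+].CC(C)[N-]C(C)C (supplies only the lithium of intermediates 9 and 10; nothing from it remains in 11)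
Why: Lateral (vinylogous) lithiation and dianion alkylation: after N–H removal a second equivalent of base deprotonates the 2-methyl group, and this last-formed, most basic carbanion of 9 is alkylated by SN2 at the primary bromide of 10, whose hindered tertiary alkoxide is inert (the same lateral alkylation is routine for 1,2-dimethyl-4-quinolones and 2-methylquinazolin-4-ones); no stereocentre is formed.

**Compound list**
1 | methyl 10-bromodecanoate | COC(=O)CCCCCCCCCBr | starting material
2 | 11-bromoundecan-2-one | CC(=O)CCCCCCCCCBr | intermediate
3 | 11-bromo-2-methylundecan-2-ol | CC(C)(O)CCCCCCCCCBr | intermediate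
4 | methoxyallene (1-methoxypropa-1,2-diene) | COC=C=C | starting material
5 | 2-amino-N-methoxy-N-methylbenzamide | CON(C)C(=O)c1ccccc1N | starting material
6 | 1-lithio-1-methoxyallene | [Li]C(OC)=C=C | intermediate
7 | 1-(2-aminophenyl)-2-methoxybuta-2,3-dien-1-one | COC(=C=C)C(=O)c1ccccc1N | intermediate
8 | 3-methoxy-2-methylquinolin-4(1H)-one | COc1c(C)[nH]c2ccccc2c1=O | intermediate
9 | lithium 2-(lithiomethyl)-3-methoxyquinolin-4-olate (C,N/O-dianion of 8) | [Li+].[Li+].[CH2-]c1nc2ccccc2c([O-])c1OC | intermediate
10 | lithium 11-bromo-2-methylundecan-2-olate | [Li+].[O-]C(C)(C)CCCCCCCCCBr | intermediate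
11 | 2-(11-hydroxy-11-methyldodecyl)-3-methoxyquinolin-4(1H)-one (achiral) | COc1c(CCCCCCCCCCC(C)(C)O)[nH]c2ccccc2c1=O | target

**Total step count:** 3
**Longest linear sequence:** 2 steps (5 → 8 → 11, or 1 → 3 → 11)

**Steps most likely to fail, with fallbacks**

Step 2 (highest risk: the allenyl ketone 7 may decompose or fail to close the ring). The fallback replaces the allene cascade by a Camps ring closure. It sets out from 5: MeOCH2MgCl (made from MeOCH2Cl and Mg, THF, −20 °C) converts the Weinreb amide into 1-(2-aminophenyl)-2-methoxyethan-1-one F1. Ac2O in pyridine then gives N-[2-(2-methoxyacetyl)phenyl]acetamide F2. NaOH in 1,4-dioxane at 110 °C condenses the α-methoxy ketone enolate onto the acetamide carbonyl with loss of water, and the route is rejoined at 8.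

Step 3 (the dianion 9 may be poorly soluble or sluggish, or alkylate on N/O). The fallback removes the acidic N–H and works with an ordinary quinaldine monoanion. It sets out from 8: BnBr and Ag2CO3 in toluene at 80 °C give 4-(benzyloxy)-3-methoxy-2-methylquinoline F3. Lateral lithiation with LiN(i-Pr)2 (1.1 equiv, THF, −78 °C) and alkylation with the alkoxide 10 give 12-[4-(benzyloxy)-3-methoxyquinolin-2-yl]-2-methyldodecan-2-ol F4. Hydrogenolysis (H2, 1 atm, Pd/C, EtOH) removes the benzyl group and the route is rejoined at 11.

Step 1 (lowest risk: incomplete addition through enolisation of ketone 2, or loss of bromide on scale). The fallback avoids bromo carbinol 3 and brings in the tertiary alcohol by olefin metathesis after the chain is attached. It sets out from 8: the dianion 9 is alkylated with 9-bromonon-1-ene to give 2-(dec-9-en-1-yl)-3-methoxyquinolin-4(1H)-one F5. Cross-metathesis with 2-methylbut-3-en-2-ol (5 equiv) using the second-generation Grubbs catalyst RuCl2(=CHPh)(PCy3)(H2IMes) in CH2Cl2 at 40 °C gives 2-[(E)-11-hydroxy-11-methyldodec-9-en-1-yl]-3-methoxyquinolin-4(1H)-one F6. Hydrogenation (H2, 1 atm, Pd/C, EtOAc) saturates the alkene and the route is rejoined at 11.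

**Further compounds**
F1 | step 2 | 1-(2-aminophenyl)-2-methoxyethan-1-one | COCC(=O)c1ccccc1N
F2 | step 2 | N-[2-(2-methoxyacetyl)phenyl]acetamide | COCC(=O)c1ccccc1NC(C)=O
F3 | step 3 | 4-(benzyloxy)-3-methoxy-2-methylquinoline | COc1c(C)nc2ccccc2c1OCc1ccccc1
F4 | step 3 | 12-[4-(benzyloxy)-3-methoxyquinolin-2-yl]-2-methyldodecan-2-ol | COc1c(CCCCCCCCCCC(C)(C)O)nc2ccccc2c1OCc1ccccc1
F5 | step 1 | 2-(dec-9-en-1-yl)-3-methoxyquinolin-4(1H)-one | COc1c(CCCCCCCCC=C)[nH]c2ccccc2c1=O
F6 | step 1 | 2-[(E)-11-hydroxy-11-methyldodec-9-en-1-yl]-3-methoxyquinolin-4(1H)-one | COc1c(CCCCCCCC/C=C/C(C)(C)O)[nH]c2ccccc2c1=O
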